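**Strategy.** Ring A is a cyclic poly-β-carbonyl array in which the C6 carbonyl sits between the quaternary, non-enolisable C1 (methyl, prenyl) and the isobutyryl-bearing C5. Everything therefore rests on the C5–C6 disconnection: an open-chain triketo methyl ester (20) that already carries (R)-C1, the C3 benzyl link and the complete ring B as its bis(methoxymethyl) ether. One base-mediated intramolecular Claisen condensation folds this chain, forming the C5–C6 bond and ring A with C1 untouched. Compound 20 is assembled from a desymmetrised methyl(prenyl)malonate half-ester and a regiospecifically built chromene bromide through two successive β-diketone polyanion couplings; acidic removal of both acetals ends the synthesis.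

Key step: step 11

Numbering used: ring A is C1 (quaternary; methyl, prenyl), C2 (enol carbon), C3 (carries the CH2 bridge), C4 (ring ketone), C5 (carries isobutyryl), C6 (enol carbon bonded to C1). Ring B is the benzene ring of the 2H-chromene (O1, C2 … C8a).

Assumption: pig liver esterase is taken to cleave the pro-S ester group of 3, the pattern for 2-alkyl-2-methylmalonates with longer chains, so that the half-ester is (R)-4; the fallback for step 2 covers a poorer outcome.

**Route**

Step 1
Reactants: 1 dimethyl methylmalonate; 2 1-bromo-3-methylbut-2-ene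
Product: 3 dimethyl 2-methyl-2-(3-methylbut-2-en-1-yl)propanedioate
Conditions: Cs2CO3 (1.5 equiv), DMF, 0 °C → rt
Reagents that add atoms: none
Why: Malonic ester alkylation (SN2 at the primary allylic carbon) should install the prenyl group and create the prochiral quaternary carbon; no stereocentre is formed yet.

Step 2
Reactants: 3 dimethyl 2-methyl-2-(3-methylbut-2-en-1-yl)propanedioate
Product: 4 (2R)-2-(methoxycarbonyl)-2,5-dimethylhex-4-enoic acid
Conditions: pig liver esterase, 0.1 M phosphate buffer (pH 7.5), 25 °C; acidify to pH 2, extract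
Reagents that add atoms: water, O
Why: Enzymatic desymmetrisation of a prochiral 2,2-disubstituted malonate should hydrolyse only the pro-S methoxycarbonyl group, which fixes the future C1 as (R), and should stop at the half-ester because the carboxylate is no longer a substrate.

Step 3
Reactants: 5 2,4,6-trihydroxybenzaldehyde
Product: 6 2-hydroxy-4,6-bis(methoxymethoxy)benzaldehyde
Conditions: MOMCl (2.2 equiv), i-Pr2NEt (3 equiv), CH2Cl2, 0 °C → rt
Reagents that add atoms: chloromethyl methyl ether, COCCl
Why: O-Alkylation (acetal formation) should take the para hydroxyl and one ortho hydroxyl, while the last ortho hydroxyl, locked in a hydrogen bond to the aldehyde, stays free.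

Step 4
Reactants: 6 2-hydroxy-4,6-bis(methoxymethoxy)benzaldehyde
Product: 7 2,4-bis(methoxymethoxy)-6-[(2-methylbut-3-yn-2-yl)oxy]benzaldehyde
Conditions: 3-chloro-3-methylbut-1-yne (1.5 equiv), DBU (1.6 equiv), CuCl2·2H2O (1 mol%), MeCN, 0 °C → rt
Reagents that add atoms: 3-chloro-3-methylbut-1-yne, CC(C)(Cl)C#C
Why: Copper-catalysed O-propargylation of a phenoxide by a tertiary propargylic chloride is an established route to aryl 1,1-dimethylpropargyl ethers, including phenols that carry an ortho carbonyl group.

Step 5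
Reactants: 7 2,4-bis(methoxymethoxy)-6-[(2-methylbut-3-yn-2-yl)oxy]benzaldehyde
Product: 10 5,7-bis(methoxymethoxy)-2,2-dimethyl-2H-chromene-8-carbaldehyde, via ortho-allenylphenol 8 (not isolated), via ortho-quinone methide 9 (not isolated)
Conditions: o-xylene, 140 °C
Reagents that add atoms: none
Why: Aromatic propargyl Claisen rearrangement to the only free ortho carbon, enolisation, 1,5-hydrogen shift and oxa-6π electrocyclisation should give the 2,2-dimethylchromene, and because the two other oxygens are capped as acetals the pyran oxygen can only be the propargylated one, so the ring fusion is unambiguous.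

Step 6
Reactants: 10 5,7-bis(methoxymethoxy)-2,2-dimethyl-2H-chromene-8-carbaldehyde
Product: 11 [5,7-bis(methoxymethoxy)-2,2-dimethyl-2H-chromen-8-yl]methanol
Conditions: NaBH4, MeOH, 0 °C
Reagents that add atoms: none
Why: Borohydride reduction of the aryl aldehyde should leave the acetals and the chromene double bond untouched.

Step 7
Reactants: 11 [5,7-bis(methoxymethoxy)-2,2-dimethyl-2H-chromen-8-yl]methanol
Product: 13 1-[8-(hydroxymethyl)-5,7-bis(methoxymethoxy)-2,2-dimethyl-2H-chromen-6-yl]-2-methylpropan-1-one, via dilithio species 12 (not isolated)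
Conditions: n-BuLi (2.3 equiv), THF, −20 → 0 °C; then N-methoxy-N-methylisobutyramide (1.5 equiv), −78 °C → rt; AcOH
Reagents that add atoms: N-methoxy-N,2-dimethylpropanamide, CC(C)C(=O)N(C)OC
Why: After the alkoxide has formed, directed ortho-metalation should remove the single aromatic hydrogen, which lies between the two methoxymethoxy groups, and the aryllithium is acylated by the Weinreb amide through a chelate that releases the ketone only on work-up.

Step 8
Reactants: 13 1-[8-(hydroxymethyl)-5,7-bis(methoxymethoxy)-2,2-dimethyl-2H-chromen-6-yl]-2-methylpropan-1-one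
Product: 14 1-[8-(bromomethyl)-5,7-bis(methoxymethoxy)-2,2-dimethyl-2H-chromen-6-yl]-2-methylpropan-1-one
Conditions: CBr4 (1.3 equiv), PPh3 (1.3 equiv), CH2Cl2, −20 → 0 °C; used at once
Reagents that add atoms: tetrabromomethane, BrC(Br)(Br)Br
Why: Appel bromination is neutral, so the acetals should survive, and the fully substituted ring B cannot alkylate itself.

Step 9
Reactants: 15 5-methylhexane-2,4-dione; 14 1-[8-(bromomethyl)-5,7-bis(methoxymethoxy)-2,2-dimethyl-2H-chromen-6-yl]-2-methylpropan-1-one
Product: 17 1-[5,7-bis(methoxymethoxy)-2,2-dimethyl-6-(2-methylpropanoyl)-2H-chromen-8-yl]-6-methylheptane-3,5-dione, via dilithio dianion 16 (not isolated)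
Conditions: 15 (1.5 equiv), LiN(i-Pr)2 (3.1 equiv), THF, −78 → 0 °C; then 14, −78 → −30 °C; AcOH
Reagents that add atoms: none
Why: γ-Alkylation of a β-diketone dianion: the second deprotonation takes the methyl group and not the isopropyl methine, and the terminal carbanion should displace the benzylic bromide (SN2) faster than it enolises the hindered aryl ketone.

Step 10
Reactants: 17 1-[5,7-bis(methoxymethoxy)-2,2-dimethyl-6-(2-methylpropanoyl)-2H-chromen-8-yl]-6-methylheptane-3,5-dione; 4 (2R)-2-(methoxycarbonyl)-2,5-dimethylhex-4-enoic acid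
Product: 20 methyl (2R)-2-{2-{[5,7-bis(methoxymethoxy)-2,2-dimethyl-6-(2-methylpropanoyl)-2H-chromen-8-yl]methyl}-6-methyl-3,5-dioxoheptanoyl}-2,5-dimethylhex-4-enoate (both epimers at the enolisable chain carbon C3), via acyl imidazole 18 (not isolated), via trilithio species 19 (not isolated)
Conditions: 4 (1.3 equiv), CDI (1.35 equiv), THF, rt; separately 17, LiN(i-Pr)2 (4.5 equiv: three for 17, the rest for the imidazole carried over), THF, −78 → −20 °C; combine at −78 °C, → −30 °C; AcOH at −78 °C
Reagents that add atoms: none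
Why: γ-Acylation of a β-diketone dianion by an acyl imidazole (Claisen-type C-acylation) should give the 1,3,5-triketone, since the second deprotonation takes the CH2 beside the benzyl arm and not the isopropyl methine, the aryl ketone sits as its unreactive tetrasubstituted enolate, and the acyl donor has no α-hydrogen, so (R)-C1 cannot racemise.

Step 11
Reactants: 20 methyl (2R)-2-{2-{[5,7-bis(methoxymethoxy)-2,2-dimethyl-6-(2-methylpropanoyl)-2H-chromen-8-yl]methyl}-6-methyl-3,5-dioxoheptanoyl}-2,5-dimethylhex-4-enoate
Product: 21 (4R)-2-{[5,7-bis(methoxymethoxy)-2,2-dimethyl-6-(2-methylpropanoyl)-2H-chromen-8-yl]methyl}-3,5-dihydroxy-4-methyl-4-(3-methylbut-2-en-1-yl)-6-(2-methylpropanoyl)cyclohexa-2,5-dien-1-one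
Conditions: KOt-Bu (3.5 equiv), THF, 0 °C → rt; cold 0.5 M HCl to pH 3
Reagents that add atoms: none
Why: tert-Butoxide should deprotonate C5 (between the C4 and isobutyryl carbonyls) and C3; the C5 carbanion adds to the ester carbonyl C6, methoxide leaves, and the acyltrione is at once deprotonated to its vinylogous carboxylate, which makes the closure irreversible. The closest known reaction is the Claisen (Dieckmann-type) cyclisation of 3,5-dioxo and poly-β-keto esters to 2-acylcyclohexane-1,3-diones and -1,3,5-triones, including substrates with a quaternary α-carbon. Ring A closes in the 6-exo-trig mode. No stereocentre is created: C1 takes no part, carries no hydrogen and keeps the (R) configuration set in step 2, while both C3 epimers converge because C3 becomes sp2. The step needs C-acylation over O-acylation, and this should be secured because the enol lactone formed through the C4 enolate oxygen is reopened by the liberated methoxide, whereas the carbocycle is trapped as its stabilised anion. It also needs the chain to survive, which the dianionic state (C2 and C4 held as enolates) and the poorly nucleophilic base should ensure against retro-Claisen cleavage.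

Step 12
Reactants: 21 (4R)-2-{[5,7-bis(methoxymethoxy)-2,2-dimethyl-6-(2-methylpropanoyl)-2H-chromen-8-yl]methyl}-3,5-dihydroxy-4-methyl-4-(3-methylbut-2-en-1-yl)-6-(2-methylpropanoyl)cyclohexa-2,5-dien-1-one
Product: 22 (4R)-2-{[5,7-dihydroxy-2,2-dimethyl-6-(2-methylpropanoyl)-2H-chromen-8-yl]methyl}-3,5-dihydroxy-4-methyl-4-(3-methylbut-2-en-1-yl)-6-(2-methylpropanoyl)cyclohexa-2,5-dien-1-one (target, CNP0319758.1)
Conditions: HCl (0.5 M) in MeOH, rt
Reagents that add atoms: none
Why: Acid-catalysed transacetalisation to methanol should remove both aryl methoxymethyl ethers, each assisted by the neighbouring aryl ketone, at an acidity too low to hydrate the chromene or to cyclise the prenyl group onto a ring A enol.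

**Compound list**

1 | dimethyl methylmalonate (dimethyl 2-methylpropanedioate) | COC(=O)C(C)C(=O)OC | starting material
2 | 1-bromo-3-methylbut-2-ene (prenyl bromide) | CC(C)=CCBr | starting material
3 | dimethyl 2-methyl-2-(3-methylbut-2-en-1-yl)propanedioate | COC(=O)C(C)(CC=C(C)C)C(=O)OC | intermediate
4 | (2R)-2-(methoxycarbonyl)-2,5-dimethylhex-4-enoic acid | CC(C)=CC[C@](C)(C(=O)O)C(=O)OC | intermediate
5 | 2,4,6-trihydroxybenzaldehyde | O=Cc1c(O)cc(O)cc1O | starting material
6 | 2-hydroxy-4,6-bis(methoxymethoxy)benzaldehyde | O=Cc1c(O)cc(OCOC)cc1OCOC | intermediate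
7 | 2,4-bis(methoxymethoxy)-6-[(2-methylbut-3-yn-2-yl)oxy]benzaldehyde | O=Cc1c(OCOC)cc(OCOC)cc1OC(C)(C)C#C | intermediate
8 | 2-hydroxy-4,6-bis(methoxymethoxy)-3-(3-methylbuta-1,2-dien-1-yl)benzaldehyde (ortho-allenylphenol) | O=Cc1c(O)c(C=C=C(C)C)c(OCOC)cc1OCOC | intermediate (not isolated)
9 | (5Z)-2,4-bis(methoxymethoxy)-5-(3-methylbut-2-en-1-ylidene)-6-oxocyclohexa-1,3-diene-1-carbaldehyde (ortho-quinone methide) | O=CC1=C(OCOC)C=C(OCOC)/C(=C/C=C(C)C)C1=O | intermediate (not isolated)
10 | 5,7-bis(methoxymethoxy)-2,2-dimethyl-2H-chromene-8-carbaldehyde | O=Cc1c(OCOC)cc(OCOC)c2C=CC(C)(C)Oc12 | intermediate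
11 | [5,7-bis(methoxymethoxy)-2,2-dimethyl-2H-chromen-8-yl]methanol | OCc1c(OCOC)cc(OCOC)c2C=CC(C)(C)Oc12 | intermediate
12 | lithium [6-lithio-5,7-bis(methoxymethoxy)-2,2-dimethyl-2H-chromen-8-yl]methanolate (dilithio species) | [Li]OCc1c(OCOC)c([Li])c(OCOC)c2C=CC(C)(C)Oc12 | intermediate (not isolated)
13 | 1-[8-(hydroxymethyl)-5,7-bis(methoxymethoxy)-2,2-dimethyl-2H-chromen-6-yl]-2-methylpropan-1-one | OCc1c(OCOC)c(C(=O)C(C)C)c(OCOC)c2C=CC(C)(C)Oc12 | intermediate
14 | 1-[8-(bromomethyl)-5,7-bis(methoxymethoxy)-2,2-dimethyl-2H-chromen-6-yl]-2-methylpropan-1-one | BrCc1c(OCOC)c(C(=O)C(C)C)c(OCOC)c2C=CC(C)(C)Oc12 | intermediate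
15 | 5-methylhexane-2,4-dione | CC(C)C(=O)CC(C)=O | starting material
16 | dilithium salt of the 1,3-dianion of 5-methylhexane-2,4-dione | [Li+].[Li+].[CH2-]C(=O)C=C([O-])C(C)C | intermediate (not isolated)
17 | 1-[5,7-bis(methoxymethoxy)-2,2-dimethyl-6-(2-methylpropanoyl)-2H-chromen-8-yl]-6-methylheptane-3,5-dione | CC(C)C(=O)CC(=O)CCc1c(OCOC)c(C(=O)C(C)C)c(OCOC)c2C=CC(C)(C)Oc12 | intermediate
18 | methyl (2R)-2-(1H-imidazole-1-carbonyl)-2,5-dimethylhex-4-enoate | CC(C)=CC[C@](C)(C(=O)n1ccnc1)C(=O)OC | intermediate (not isolated)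
19 | trilithium salt of 17 (diketone dianion at C2 and C4 of the heptanedione chain, plus the aryl ketone enolate) | [Li+].[Li+].[Li+].CC(C)=C([O-])c1c(OCOC)c(C[CH-]C(=O)C=C([O-])C(C)C)c2OC(C)(C)C=Cc2c1OCOC | intermediate (not isolated)
20 | methyl (2R)-2-{2-{[5,7-bis(methoxymethoxy)-2,2-dimethyl-6-(2-methylpropanoyl)-2H-chromen-8-yl]methyl}-6-methyl-3,5-dioxoheptanoyl}-2,5-dimethylhex-4-enoate (C3 epimers) | CC(C)=CC[C@](C)(C(=O)C(Cc2c(OCOC)c(C(=O)C(C)C)c(OCOC)c3c2OC(C)(C)C=C3)C(=O)CC(=O)C(C)C)C(=O)OC | intermediate
21 | (4R)-2-{[5,7-bis(methoxymethoxy)-2,2-dimethyl-6-(2-methylpropanoyl)-2H-chromen-8-yl]methyl}-3,5-dihydroxy-4-methyl-4-(3-methylbut-2-en-1-yl)-6-(2-methylpropanoyl)cyclohexa-2,5-dien-1-one | CC(C)=CC[C@]1(C)C(O)=C(Cc2c(OCOC)c(C(=O)C(C)C)c(OCOC)c3c2OC(C)(C)C=C3)C(=O)C(C(=O)C(C)C)=C1O | intermediate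
22 | (4R)-2-{[5,7-dihydroxy-2,2-dimethyl-6-(2-methylpropanoyl)-2H-chromen-8-yl]methyl}-3,5-dihydroxy-4-methyl-4-(3-methylbut-2-en-1-yl)-6-(2-methylpropanoyl)cyclohexa-2,5-dien-1-one | CC(C)=CC[C@]1(C)C(O)=C(Cc2c(O)c(C(=O)C(C)C)c(O)c3c2OC(C)(C)C=C3)C(=O)C(C(=O)C(C)C)=C1O | target

**Step count.** Total: 12 steps. Longest linear sequence: 10 steps (5 → 22, steps 3 to 12).

**Steps most likely to fail**

1. Step 11. Closure of the stabilised C5 carbanion onto an ester on a quaternary carbon may be slower than O-acylation through the C4 enolate oxygen or than base-induced cleavage of the chain, and the branched chain carrying ring B leaves little room to tune this. The fallback closes ring A before ring B is attached. It sets out from dianion 16 and acyl imidazole 18 (that is, from 15 and 4). Acylation at the unhindered terminal carbanion (THF, −78 → −30 °C) should give methyl (2R)-2,5-dimethyl-2-(6-methyl-3,5-dioxoheptanoyl)hex-4-enoate F1. Its Claisen cyclisation on the unbranched chain (NaOMe, MeOH, rt → 50 °C) should give (4R)-3,5-dihydroxy-4-methyl-4-(3-methylbut-2-en-1-yl)-2-(2-methylpropanoyl)cyclohexa-2,5-dien-1-one F2. C-Alkylation of the sodium salt of F2 at its only ring CH (C3) with bromide 14 (NaOMe, MeOH, 0 °C) comes back to the route at 21, and step 12 follows.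

2. Step 10. Addition of the hindered secondary carbanion of 19 to an acyl imidazole on a quaternary carbon may be too slow, so that proton transfer and O-acylation take over. The fallback makes the C2–C3 bond by aldol addition and corrects the oxidation level afterwards. It sets out from 4. Reduction of the acid through its mixed anhydride (i-BuOCOCl, N-methylmorpholine, THF, −15 °C; NaBH4, MeOH) should give methyl (2R)-2-(hydroxymethyl)-2,5-dimethylhex-4-enoate F3. Dess–Martin oxidation (NaHCO3, CH2Cl2) should give the non-enolisable aldehyde methyl (2R)-2-formyl-2,5-dimethylhex-4-enoate F4. Addition of 19 to F4 at −78 °C should give the β-hydroxy diketone methyl (2R)-2-{2-{[5,7-bis(methoxymethoxy)-2,2-dimethyl-6-(2-methylpropanoyl)-2H-chromen-8-yl]methyl}-1-hydroxy-6-methyl-3,5-dioxoheptyl}-2,5-dimethylhex-4-enoate F5 as a diastereomer mixture. Dess–Martin oxidation of the carbinol comes back to the route at 20.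

3. Step 2. The esterase may discriminate the two enantiotopic ester groups poorly, or in the opposite sense, so that 4 would not be a single enantiomer. The fallback replaces desymmetrisation by classical resolution. It sets out from 3. Half-saponification (KOH, 1 equiv, MeOH, rt) should give racemic 2-(methoxycarbonyl)-2,5-dimethylhex-4-enoic acid F6. Fractional crystallisation with one enantiomer of 1-phenylethylamine should give 1-phenylethylammonium (2R)-2-(methoxycarbonyl)-2,5-dimethylhex-4-enoate F7; the enantiomer taken is the one whose salt with the (R)-acid proves the less soluble. Acidification of F7 comes back to the route at 4.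

**Further compounds**

F1 | step 11 | methyl (2R)-2,5-dimethyl-2-(6-methyl-3,5-dioxoheptanoyl)hex-4-enoate | CC(C)=CC[C@](C)(C(=O)CC(=O)CC(=O)C(C)C)C(=O)OC
F2 | step 11 | (4R)-3,5-dihydroxy-4-methyl-4-(3-methylbut-2-en-1-yl)-2-(2-methylpropanoyl)cyclohexa-2,5-dien-1-one | CC(C)=CC[C@]1(C)C(O)=CC(=O)C(C(=O)C(C)C)=C1O
F3 | step 10 | methyl (2R)-2-(hydroxymethyl)-2,5-dimethylhex-4-enoate | CC(C)=CC[C@](C)(CO)C(=O)OC
F4 | step 10 | methyl (2R)-2-formyl-2,5-dimethylhex-4-enoate | CC(C)=CC[C@](C)(C=O)C(=O)OC
F5 | step 10 | methyl (2R)-2-{2-{[5,7-bis(methoxymethoxy)-2,2-dimethyl-6-(2-methylpropanoyl)-2H-chromen-8-yl]methyl}-1-hydroxy-6-methyl-3,5-dioxoheptyl}-2,5-dimethylhex-4-enoate (diastereomer mixture) | CC(C)=CC[C@](C)(C(O)C(Cc2c(OCOC)c(C(=O)C(C)C)c(OCOC)c3c2OC(C)(C)C=C3)C(=O)CC(=O)C(C)C)C(=O)OC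
F6 | step 2 | racemic 2-(methoxycarbonyl)-2,5-dimethylhex-4-enoic acid | CC(C)=CCC(C)(C(=O)O)C(=O)OC
F7 | step 2 | 1-phenylethylammonium (2R)-2-(methoxycarbonyl)-2,5-dimethylhex-4-enoate (single amine enantiomer, drawn without its configuration) | CC(C)=CC[C@](C)(C(=O)[O-])C(=O)OC.CC([NH3+])c1ccccc1
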